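**Retrosynthetic overview**

1. C3–C4 (key): the target holds a homoallylic alcohol, O–C2–C3–C4=C5. C3 is an unsubstituted CH2 next to the carbinol C2, so it can be the CH2 of an oxirane (methyl (R)-glycidate, C1–C3, C2 configuration bought). C4 is an sp2 carbon of the Z-trisubstituted alkene, so it can be carried as an alkenyl iodide. The two electrophilic carbons are joined by nickel-catalysed reductive cross-electrophile coupling, which should release the unprotected target in the last step.
2. C4=C5: the (Z)-alkenyl iodide (C4–C15 plus furan) from the C5 aldehyde by Z-selective Wittig iodo-ethylidenation.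
3. C10–C11: the (9E,11E)-diene by Suzuki coupling of an (E)-alkenyl iodide (C11–C15, furan) with an (E)-alkenylboronate (C5–C10).
4. West piece: 3-bromofuran plus a C5 silylalkyne Grignard reagent (Kumada), desilylation, Zr-catalysed carboalumination/iodination (sets 11E). East piece: (S)-β-citronellene supplies C8; ozonolysis of its trisubstituted alkene gives the C5 aldehyde, cross-metathesis with vinyl-Bpin sets 9E.
5. Rings: none is formed. The furan is bought as 3-bromofuran; the only other ring, the oxirane of the glycidate, is opened in the key step.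

Key step: step 8

Assumption: C8 comes from the chiral pool, so commercial (S)-β-citronellene is assumed to be of high enantiomeric purity (or enriched before use), since no later step can correct it; locants C1–C15 are those of the pentadecatrienoate chain of the target.

**Route**

Step 1
Reactants: 1 3-bromofuran; 2 5-chloro-1-(trimethylsilyl)pent-1-yne
Product: 4 3-[5-(trimethylsilyl)pent-4-yn-1-yl]furan, via Grignard reagent 3 (not isolated)
Conditions: 2, Mg, THF, 60 °C; then 1, NiCl2(dppp) (3 mol %), THF, 0 °C → rt
Reagents that add atoms: none
Why: Kumada–Corriu coupling of a primary alkyl Grignard reagent with 3-bromofuran under Ni(dppp) catalysis is a standard entry to 3-alkylfurans, and the silyl cap keeps the acetylenic C–H away from the Grignard reagent.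

Step 2
Reactants: 4 3-[5-(trimethylsilyl)pent-4-yn-1-yl]furan
Product: 5 3-(pent-4-yn-1-yl)furan
Conditions: K2CO3 (cat.), MeOH, rt
Reagents that add atoms: none
Why: Base-catalysed methanolysis of the C(sp)–Si bond (protodesilylation) should free the terminal alkyne without touching the furan.

Step 3
Reactants: 5 3-(pent-4-yn-1-yl)furan
Product: 7 3-[(4E)-5-iodo-4-methylpent-4-en-1-yl]furan, via alkenylalane 6 (not isolated)
Conditions: Me3Al (2.5 equiv), Cp2ZrCl2 (0.25 equiv), CH2Cl2, 0 °C → rt; then I2, THF, −30 → 0 °C
Reagents that add atoms: trimethylaluminium, C[Al](C)C; iodine, II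
Why: Negishi zirconium-catalysed carboalumination adds CH3 and Al syn across the terminal alkyne with aluminium on the terminal carbon, and iodinolysis of the C–Al bond with retention should fix the later 11E geometry (CH3 cis to iodine).

Step 4
Reactants: 8 (S)-β-citronellene [(3S)-3,7-dimethylocta-1,6-diene]
Product: 10 (4S)-4-methylhex-5-enal, via ozonide 9 (not isolated)
Conditions: O3 (1 equiv, Sudan Red 7B end point), CH2Cl2, −78 °C; then Me2S, −78 °C → rt
Reagents that add atoms: ozone, [O-][O+]=O
Why: In this chemoselective ozonolysis the electron-rich trisubstituted alkene should react much faster than the monosubstituted vinyl group, so a dye-indicated end point should cleave only the isopropylidene unit and leave the C8 stereocentre (not α to the new carbonyl) untouched.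

Step 5
Reactants: 10 (4S)-4-methylhex-5-enal; 11 vinylboronic acid pinacol ester
Product: 12 (4S,5E)-4-methyl-6-(4,4,5,5-tetramethyl-1,3,2-dioxaborolan-2-yl)hex-5-enal
Conditions: 11 (3 equiv), Hoveyda–Grubbs II catalyst (3 mol %), CH2Cl2, 40 °C
Reagents that add atoms: none
Why: Olefin cross-metathesis of a terminal alkene with vinyl-Bpin, which is reluctant to homodimerise, should give the (E)-alkenylboronate under steric control, the aldehyde being tolerated by the ruthenium carbene.

Step 6
Reactants: 7 3-[(4E)-5-iodo-4-methylpent-4-en-1-yl]furan; 12 (4S,5E)-4-methyl-6-(pinacolboryl)hex-5-enal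
Product: 13 (4S,5E,7E)-11-(furan-3-yl)-4,8-dimethylundeca-5,7-dienal
Conditions: Pd(dppf)Cl2·CH2Cl2 (5 mol %), K3PO4 (aq.), THF, rt
Reagents that add atoms: none
Why: Suzuki–Miyaura alkenyl–alkenyl coupling proceeds with retention at both partners and should therefore deliver the (E,E)-diene, the mild phosphate base at room temperature sparing the enolisable aldehyde.

Step 7
Reactants: 13 (4S,5E,7E)-11-(furan-3-yl)-4,8-dimethylundeca-5,7-dienal
Product: 14 3-[(4E,6E,8S,11Z)-12-iodo-4,8-dimethyltrideca-4,6,11-trien-1-yl]furan
Conditions: EtPPh3I, n-BuLi, THF, rt; I2, −78 °C; NaHMDS, −20 °C; then 13, −78 → −20 °C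
Reagents that add atoms: ethyltriphenylphosphonium iodide, CC[P+](c1ccccc1)(c1ccccc1)c1ccccc1.[I-]; iodine, II
Why: In this Stork–Zhao-type Wittig iodo-olefination the unstabilised α-iodoethylidene ylide should add to the aldehyde under kinetic control through the cis-oxaphosphetane that places iodine cis to the chain, giving the (Z)-2-iodoalkene that carries the 4Z geometry.

Step 8
Reactants: 14 3-[(4E,6E,8S,11Z)-12-iodo-4,8-dimethyltrideca-4,6,11-trien-1-yl]furan; 15 methyl (R)-glycidate [methyl (2R)-oxirane-2-carboxylate]
Product: 17 methyl (2R,4Z,8S,9E,11E)-15-(furan-3-yl)-2-hydroxy-4,8,12-trimethylpentadeca-4,9,11-trienoate (target), via iodohydrin 16 (not isolated)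
Conditions: 15 (2 equiv), NiCl2·glyme (10 mol %), 2,2′-bipyridine (10 mol %), NaI (25 mol %), Et3N·HCl (1.2 equiv), Mn powder (2 equiv), DMPU, rt
Reagents that add atoms: none
Why: Et3NH+/I− should open the oxirane of 15 by SN2 at the unsubstituted C3 to give iodohydrin 16 without touching the C2–O bond, while Ni(0)(bpy) adds oxidatively to the C(sp2)–I bond of 14; iodine-atom abstraction from 16 by nickel gives the primary C3 radical, the alkenylnickel(II) species captures it, reductive elimination from Ni(III) forms C3–C4, and Mn returns nickel to its low-valent state. The closest known reaction type is the Ni/bipyridine-catalysed reductive cross-electrophile coupling of terminal epoxides with aryl and alkenyl halides under iodide co-catalysis; a glycidic ester and a trisubstituted (Z)-alkenyl iodide are new substrates for it, not a new reaction. No ring is closed: the oxirane is a temporary ring that activates C3 and carries the C2 oxygen, and it is opened here. No stereocentre is formed: C2 keeps the configuration of 15 because only the C3–O bond breaks, the 4Z geometry is that of 14 because oxidative addition and reductive elimination at the alkenyl carbon go with retention, and C8 is remote. The step needs cross- over homo-coupling, which the different activation modes of the two electrophiles (two-electron at C(sp2)–I, one-electron at C(sp3)–I) and the slow release of 16 from the epoxide should secure, and it needs opening at C3 and not C2, which the unhindered CH2 terminus secures. The free hydroxyl, the ester, the 1,3-diene and the furan offer no bond that Mn/Ni(bpy) reduces at room temperature, so no protecting group is needed and the coupling gives the target directly.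

**Compound list**

1 | 3-bromofuran | Brc1ccoc1 | starting material
2 | 5-chloro-1-(trimethylsilyl)pent-1-yne | C[Si](C)(C)C#CCCCCl | starting material
3 | [5-(trimethylsilyl)pent-4-yn-1-yl]magnesium chloride | C[Si](C)(C)C#CCCC[Mg]Cl | intermediate
4 | 3-[5-(trimethylsilyl)pent-4-yn-1-yl]furan | C[Si](C)(C)C#CCCCc1ccoc1 | intermediate
5 | 3-(pent-4-yn-1-yl)furan | C#CCCCc1ccoc1 | intermediate
6 | [(1E)-5-(furan-3-yl)-2-methylpent-1-en-1-yl]dimethylalumane | C[Al](C)/C=C(\C)CCCc1ccoc1 | intermediate
7 | 3-[(4E)-5-iodo-4-methylpent-4-en-1-yl]furan | I/C=C(\C)CCCc1ccoc1 | intermediate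
8 | (S)-β-citronellene, (3S)-3,7-dimethylocta-1,6-diene | C=C[C@@H](C)CCC=C(C)C | starting material
9 | 3,3-dimethyl-5-[(3S)-3-methylpent-4-en-1-yl]-1,2,4-trioxolane (ozonide, epimers at C5 of the ring) | C=C[C@@H](C)CCC1OOC(C)(C)O1 | intermediate
10 | (4S)-4-methylhex-5-enal | C=C[C@@H](C)CCC=O | intermediate
11 | vinylboronic acid pinacol ester, 2-ethenyl-4,4,5,5-tetramethyl-1,3,2-dioxaborolane | C=CB1OC(C)(C)C(C)(C)O1 | starting material
12 | (4S,5E)-4-methyl-6-(4,4,5,5-tetramethyl-1,3,2-dioxaborolan-2-yl)hex-5-enal | O=CCC[C@H](C)/C=C/B1OC(C)(C)C(C)(C)O1 | intermediate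
13 | (4S,5E,7E)-11-(furan-3-yl)-4,8-dimethylundeca-5,7-dienal | O=CCC[C@H](C)/C=C/C=C(\C)CCCc1ccoc1 | intermediate
14 | 3-[(4E,6E,8S,11Z)-12-iodo-4,8-dimethyltrideca-4,6,11-trien-1-yl]furan | I/C(C)=C\CC[C@H](C)/C=C/C=C(\C)CCCc1ccoc1 | intermediate
15 | methyl (R)-glycidate, methyl (2R)-oxirane-2-carboxylate | COC(=O)[C@H]1CO1 | starting material
16 | methyl (2S)-2-hydroxy-3-iodopropanoate | COC(=O)[C@H](O)CI | intermediate
17 | methyl (2R,4Z,8S,9E,11E)-15-(furan-3-yl)-2-hydroxy-4,8,12-trimethylpentadeca-4,9,11-trienoate | COC(=O)[C@H](O)C/C(C)=C\CC[C@H](C)/C=C/C=C(\C)CCCc1ccoc1 | target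

**Step count**

Total: 8 steps. Longest linear sequence: 6 steps (steps 1, 2, 3, 6, 7, 8); the east branch (steps 4, 5) joins at step 6.

**Steps most likely to fail**

Step 8 (key coupling). Reductive dimerisation or protodeiodination of the alkenyl iodide may outrun capture of the C3 radical. The radical may add to the diene or the furan, the alkenylnickel species may lose its Z geometry, or the iodohydrin may be reduced to acrylate. Fallback, same bond by polar chemistry of known type: from 14, iodine–lithium exchange (t-BuLi, 2 equiv, Et2O, −78 °C) should give the alkenyllithium F1. MgBr2·OEt2 then converts it into the alkenylmagnesium bromide F2. Copper-catalysed opening of 15 at C3 (CuI 10 mol %, THF, −40 °C, 15 in excess) with NH4Cl work-up is the standard reaction of glycidic esters with alkenyl Grignard reagents and should give the target. The fallback sets out from 14 and comes back at 17.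

Step 7 (iodo-olefination). The α-iodo ylide may decompose before it meets the aldehyde, leaving low conversion. Residual non-iodinated ylide gives the ethylidene alkene, and Z-selectivity may erode. Fallback, Wittig–Schlosser (β-oxido ylide) route in which iodine is introduced after the C–C bond is made: from 13, ethylidenetriphenylphosphorane (EtPPh3Br, PhLi, THF/Et2O, LiBr present) adds at −78 °C to give the lithium β-oxido phosphonium bromide F3. A second equivalent of PhLi (−78 → −30 °C) gives the β-lithiooxy ylide F4. Iodine at −78 °C gives the α-iodo β-lithiooxy phosphonium iodide F5, which should lose triphenylphosphine oxide on warming. As with other electrophiles in this reaction type, the electrophile is expected to end up cis to the aldehyde-derived chain, which is the geometry of 14. The fallback sets out from 13 and comes back at 14.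

Step 6 (diene coupling). Base-induced aldol self-condensation of the enolisable aldehyde and protodeboronation may compete with transmetalation. Fallback, mask the aldehyde before the coupling: from 12, acetalisation (HC(OMe)3, MeOH, PPTS, rt) should give the boronate acetal 2-[(1E,3S)-6,6-dimethoxy-3-methylhex-1-en-1-yl]-4,4,5,5-tetramethyl-1,3,2-dioxaborolane F6. Suzuki coupling of F6 with 7 under the conditions of step 6 (or with stronger base and heating) gives the diene acetal 3-[(4E,6E,8S)-11,11-dimethoxy-4,8-dimethylundeca-4,6-dien-1-yl]furan F7. Mild hydrolysis (aqueous oxalic acid, THF, rt) returns the aldehyde. The fallback sets out from 12 and comes back at 13.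

**Further compounds**

F1 | step 8 | alkenyllithium from 14 (Li in place of I, C=C geometry retained) | [Li]/C(C)=C\CC[C@H](C)/C=C/C=C(\C)CCCc1ccoc1
F2 | step 8 | alkenylmagnesium bromide from F1 (MgBr in place of Li, geometry retained) | Br[Mg]/C(C)=C\CC[C@H](C)/C=C/C=C(\C)CCCc1ccoc1
F3 | step 7 | lithium β-oxido phosphonium bromide (Wittig betaine–LiBr adduct of 13, new sp3 centres undefined) | CC([P+](c1ccccc1)(c1ccccc1)c1ccccc1)C(O[Li])CC[C@H](C)/C=C/C=C(\C)CCCc1ccoc1.[Br-]
F4 | step 7 | β-lithiooxy phosphonium ylide from F3 | CC(=P(c1ccccc1)(c1ccccc1)c1ccccc1)C(O[Li])CC[C@H](C)/C=C/C=C(\C)CCCc1ccoc1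
F5 | step 7 | α-iodo β-lithiooxy phosphonium iodide from F4 | CC(I)([P+](c1ccccc1)(c1ccccc1)c1ccccc1)C(O[Li])CC[C@H](C)/C=C/C=C(\C)CCCc1ccoc1.[I-]
F6 | step 6 | 2-[(1E,3S)-6,6-dimethoxy-3-methylhex-1-en-1-yl]-4,4,5,5-tetramethyl-1,3,2-dioxaborolane | COC(OC)CC[C@H](C)/C=C/B1OC(C)(C)C(C)(C)O1
F7 | step 6 | 3-[(4E,6E,8S)-11,11-dimethoxy-4,8-dimethylundeca-4,6-dien-1-yl]furan | COC(OC)CC[C@H](C)/C=C/C=C(\C)CCCc1ccoc1
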